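**Strategy.** Ring B is disconnected across C5–C10 and C6–C7 as a Diels–Alder retron. An oxazaborolidinium-catalysed intramolecular Diels–Alder reaction of the acyclic (2E,8E)-trienal 13 joins the 2-silyloxy diene C7=C8(OSi)–C9=C10 to the enal C5=C6 through the C1–C4 tether. This closes rings A and B in one operation and sets C5 and C10 (trans ring fusion, absolute configuration). The step exploits the C8 oxygen (diene donor), the C4 gem-dimethyl group (tether) and the C10 methyl (diene terminus). The formyl group is a traceless handle. The Δ8(9) silyl enol ether then directs C9 alkylation, and C17 and the C6–C8 oxygens are added under substrate control.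

Key step: step 7

Remark: locants C1–C20 are labdane locants (C18/C19 on C4, C20 on C10, C17 on C8, C16 on C13) and α/β have their usual meaning; the oxazaborolidine enantiomer of step 7 is the one that gives the configuration drawn.

Step 1
Reactants: 1 methyl isobutyrate; 2 5-iodopent-1-yne
Product: 4 methyl 2,2-dimethylhept-6-ynoate, via lithium enolate 3 (not isolated)
Conditions: LiN(iPr)2, THF, −78 °C; then 2, DMPU, −78 °C to rt
Reagents that add atoms: none
Why: Enolate SN2 alkylation of the fully substituted ester enolate with a primary iodide should build the C4 quaternary carbon, the alkyne C–H being less acidic than the ester α-C–H.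

Step 2
Reactants: 4 methyl 2,2-dimethylhept-6-ynoate; 5 trimethylaluminium (Me3Al); 6 acetyl chloride
Product: 8 methyl (6E)-2,2,6-trimethyl-8-oxonon-6-enoate, via alkenylalane 7 (not isolated)
Conditions: Me3Al, Cp2ZrCl2 (10 mol%), H2O (1 equiv), CH2Cl2, −20 °C; volatiles removed; then AcCl, Pd(PPh3)4 (5 mol%), THF, 0 °C to rt
Reagents that add atoms: none
Why: Negishi carboalumination adds CH3 and Al syn across the terminal alkyne (methyl to the internal carbon) and the palladium-catalysed acylation proceeds with retention, which should fix the (E)-enone with the C10 methyl cis to the acyl group while the hindered ester survives at low temperature.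

Step 3
Reactants: 8 methyl (6E)-2,2,6-trimethyl-8-oxonon-6-enoate
Product: 9 methyl (6E)-2,2,6-trimethyl-8-[(triisopropylsilyl)oxy]nona-6,8-dienoate
Conditions: iPr3SiOTf, Et3N, CH2Cl2, 0 °C
Reagents that add atoms: triisopropylsilyl trifluoromethanesulfonate, CC(C)[Si](OS(=O)(=O)C(F)(F)F)(C(C)C)C(C)C
Why: Soft enolisation of the methyl ketone (silyl triflate and amine) should give the cross-conjugated 2-silyloxy diene by α′-deprotonation, the bulky silyl group being chosen for stability toward the Lewis acid of step 7.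

Step 4
Reactants: 9 methyl (6E)-2,2,6-trimethyl-8-[(triisopropylsilyl)oxy]nona-6,8-dienoate
Product: 10 (6E)-2,2,6-trimethyl-8-[(triisopropylsilyl)oxy]nona-6,8-dienal
Conditions: iBu2AlH (1.05 equiv), CH2Cl2, −78 °C; aq. potassium sodium tartrate
Reagents that add atoms: none
Why: Partial hydride reduction of an α-quaternary ester should stop at the aldehyde because the hindered tetrahedral aluminate persists at −78 °C.

Step 5
Reactants: 10 (6E)-2,2,6-trimethyl-8-[(triisopropylsilyl)oxy]nona-6,8-dienal; 11 diethyl {2-[methoxy(methyl)amino]-2-oxoethyl}phosphonate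
Product: 12 (2E,8E)-N-methoxy-N,4,4,8-tetramethyl-10-[(triisopropylsilyl)oxy]undeca-2,8,10-trienamide
Conditions: LiCl, DBU, MeCN, rt
Reagents that add atoms: none
Why: Horner–Wadsworth–Emmons olefination of the non-enolisable aldehyde under mild LiCl/amine conditions should give the (E)-enamide and leave the silyl dienol ether intact.

Step 6
Reactants: 12 (2E,8E)-N-methoxy-N,4,4,8-tetramethyl-10-[(triisopropylsilyl)oxy]undeca-2,8,10-trienamide
Product: 13 (2E,8E)-4,4,8-trimethyl-10-[(triisopropylsilyl)oxy]undeca-2,8,10-trienal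
Conditions: iBu2AlH, THF, −78 °C; aq. potassium sodium tartrate, 0 °C
Reagents that add atoms: none
Why: Hydride reduction of the N-methoxy-N-methylamide stops at the chelated hemiaminal and releases the (E)-enal on cold work-up, so the triene is not heated before the catalytic step.

Step 7
Reactants: 13 (2E,8E)-4,4,8-trimethyl-10-[(triisopropylsilyl)oxy]undeca-2,8,10-trienal
Product: 14 (1S,4aS,8aS)-4a,8,8-trimethyl-3-[(triisopropylsilyl)oxy]-1,2,4a,5,6,7,8,8a-octahydronaphthalene-1-carbaldehyde
Conditions: 3,3-diphenyl-1-(o-tolyl)tetrahydro-1H,3H-pyrrolo[1,2-c][1,3,2]oxazaborole (20 mol%, enantiomer giving the (1S,4aS,8aS)-adduct), Tf2NH (16 mol%), CH2Cl2, −78 to −20 °C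
Reagents that add atoms: none
Why: Coordination of the formyl oxygen to the cationic boron Lewis acid lowers the enal LUMO and the tethered diene adds in a concerted, asynchronous [4+2] cycloaddition; the closest known reaction types are the oxazaborolidinium-catalysed Diels–Alder reactions of 2-silyloxy dienes with enals and the catalytic enantioselective intramolecular Diels–Alder reactions of 1,3,9-decatrienals. Ring B is the cycloaddition ring itself (both new σ-bonds, C5–C10 and C6–C7, lie in it), and ring A closes through the C5–C10 bond in the fused type 1 intramolecular mode, the four-carbon tether C1–C4 linking diene terminus and dienophile. The trans relation of C5-H and C6-H follows from the (E)-enal, and the trans ring fusion (C5-H α, C10-CH3 β) from the endo orientation of the formyl group combined with the (E)-C9=C10 geometry (tether outside, methyl inside). The absolute configuration at C5, C6 and C10 is set by the catalyst, which shields one enal face so that the diene adds to the Si face at C6. The step needs endo over exo selectivity (trans versus cis decalin), which Lewis-acid activation of the (E)-enal should secure, and the tether, helped by the C4 gem-dimethyl group, enforces the regiochemistry against the electronic preference of the 2-silyloxy diene.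

Step 8
Reactants: 14 (1S,4aS,8aS)-4a,8,8-trimethyl-3-[(triisopropylsilyl)oxy]-1,2,4a,5,6,7,8,8a-octahydronaphthalene-1-carbaldehyde
Product: 15 triisopropyl{[(4aS,8aS)-5,5,8a-trimethyl-3,4,4a,5,6,7,8,8a-octahydronaphthalen-2-yl]oxy}silane
Conditions: RhCl(PPh3)3 (1.1 equiv), toluene, 110 °C
Reagents that add atoms: none
Why: Tsuji–Wilkinson decarbonylation (formyl C–H oxidative addition, CO extrusion, reductive elimination) should remove the activating group as CO without touching C5, C10 or the silyl enol ether.

Step 9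
Reactants: 15 triisopropyl{[(4aS,8aS)-5,5,8a-trimethyl-3,4,4a,5,6,7,8,8a-octahydronaphthalen-2-yl]oxy}silane; 16 1-bromobut-2-yne
Product: 19 14,15,17-trinorlabd-12-yn-8-one [(1R,4aS,8aS)-1-(but-2-yn-1-yl)-5,5,8a-trimethyloctahydronaphthalen-2(1H)-one], via sulfonium enolate 17 (not isolated), via 9-epi ketone 18 (not isolated)
Conditions: (Me2N)3S+ Me3SiF2− (TASF), THF, 0 °C; then 16, −78 to 0 °C; then NaOMe (cat.), MeOH, rt
Reagents that add atoms: none
Why: Fluoride cleavage of the silyl enol ether gives the regiodefined Δ8(9) enolate, whose SN2 propargylation at C9 occurs anti to the C10 methyl, and methoxide equilibration should then place the side chain equatorial (9β, 9α-H), which is also the product of protonation from the open α face.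

Step 10
Reactants: 19 14,15,17-trinorlabd-12-yn-8-one
Product: 21 14,15,17-trinorlabd-7-en-12-yn-8-yl trifluoromethanesulfonate, via potassium enolate 20 (not isolated)
Conditions: KN(SiMe3)2, THF, −78 °C; then N-(5-chloropyridin-2-yl)-1,1,1-trifluoro-N-[(trifluoromethyl)sulfonyl]methanesulfonamide, −78 °C
Reagents that add atoms: N-(5-chloropyridin-2-yl)-1,1,1-trifluoro-N-[(trifluoromethyl)sulfonyl]methanesulfonamide, O=S(=O)(N(c1ccc(Cl)cn1)S(=O)(=O)C(F)(F)F)C(F)(F)F
Why: Kinetic deprotonation should occur at the unhindered C7 methylene (C9-H is tertiary and flanked by quaternary C10) and O-sulfonylation of the enolate gives the Δ7 enol triflate.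

Step 11
Reactants: 21 14,15,17-trinorlabd-7-en-12-yn-8-yl trifluoromethanesulfonate; 22 methylzinc chloride (MeZnCl)
Product: 23 14,15-dinorlabd-7-en-12-yne [(4aS,5S,8aS)-5-(but-2-yn-1-yl)-1,1,4a,6-tetramethyl-1,2,3,4,4a,5,8,8a-octahydronaphthalene]
Conditions: MeZnCl, Pd(PPh3)4 (5 mol%), THF, 50 °C
Reagents that add atoms: none
Why: Negishi cross-coupling of the enol triflate installs C17 on C8 and keeps the double bond at C7=C8.

Step 12
Reactants: 23 14,15-dinorlabd-7-en-12-yne
Product: 24 14,15-dinorlabd-12-yne-7α,8α-diol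
Conditions: OsO4 (5 mol%), N-methylmorpholine N-oxide, acetone/t-BuOH/H2O, rt to 40 °C
Reagents that add atoms: osmium tetroxide, O=[Os](=O)(=O)=O; N-methylmorpholine N-oxide, C[N+]1([O-])CCOCC1; water, O
Why: Catalytic OsO4 syn-dihydroxylation should occur on the α face of the trisubstituted Δ7 alkene, anti to the axial C10 methyl, setting 8α-OH/8β-CH3 (and 7α-OH), while the internal alkyne reacts far more slowly.

Step 13
Reactants: 24 14,15-dinorlabd-12-yne-7α,8α-diol; 25 vinyl bromide
Product: 27 labda-12E,14-diene-7α,8α-diol, via alkenylzirconocene 26 (not isolated)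
Conditions: Cp2Zr(H)Cl (3.5 equiv), THF, rt to 45 °C; then ZnCl2 (20 mol%), Pd(PPh3)4 (5 mol%), vinyl bromide, rt
Reagents that add atoms: none
Why: Hydrozirconation adds Zr–H syn and, after equilibration with excess reagent, places zirconium on the methyl-bearing carbon C13, so that zinc-assisted Negishi coupling with retention should give the (12E)-diene, the hydroxyl groups being carried as zirconium alkoxides.

Step 14
Reactants: 27 labda-12E,14-diene-7α,8α-diol
Product: 28 8α-hydroxylabda-12E,14-dien-7-one
Conditions: SO3·pyridine, DMSO, iPr2NEt, CH2Cl2, 0 °C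
Reagents that add atoms: none
Why: Parikh–Doering oxidation converts the secondary axial 7α-alcohol into the ketone without glycol cleavage, the tertiary 8α-OH being unoxidisable and the diene inert.

Step 15
Reactants: 28 8α-hydroxylabda-12E,14-dien-7-one
Product: 30 6α,8α-dihydroxylabda-12E,14-dien-7-one, via dipotassium enolate 29 (not isolated)
Conditions: KN(SiMe3)2 (2.3 equiv), THF, −78 °C; then 3-phenyl-2-(phenylsulfonyl)oxaziridine, −78 °C; AcOH
Reagents that add atoms: 3-phenyl-2-(phenylsulfonyl)oxaziridine, O=S(=O)(c1ccccc1)N1OC1c1ccccc1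
Why: The ketone can enolise only toward C6, and in this enolate α-hydroxylation with the N-sulfonyloxaziridine the oxidant should attack the α face because the β face of C6 is blocked by the axial methyl groups on C4, C8 and C10, giving the equatorial 6α-OH.

Step 16
Reactants: 30 6α,8α-dihydroxylabda-12E,14-dien-7-one; 31 angelic acid [(Z)-2-methylbut-2-enoic acid]
Product: 33 8α-hydroxy-7-oxolabda-12E,14-dien-6α-yl (Z)-2-methylbut-2-enoate, via mixed anhydride 32 (not isolated)
Conditions: 31, 2,4,6-trichlorobenzoyl chloride, Et3N, toluene, rt; then 30, toluene, 80 °C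
Reagents that add atoms: none
Why: Yamaguchi esterification through the preformed mixed anhydride, run without a nucleophilic catalyst to preserve the (Z)-geometry, should acylate only the secondary 6α-OH, the tertiary 8α-OH being inert.

Step 17
Reactants: 33 8α-hydroxy-7-oxolabda-12E,14-dien-6α-yl (Z)-2-methylbut-2-enoate
Product: 34 7β,8α-dihydroxylabda-12E,14-dien-6α-yl (Z)-2-methylbut-2-enoate (CNP0189082.1)
Conditions: NaBH4, CeCl3·7H2O, MeOH, −40 °C; AcOH quench
Reagents that add atoms: none
Why: In this Luche reduction hydride should add axially from the α face of C7 (the β face carries the axial C8 methyl), giving the equatorial 7β-OH, while low temperature and an acidic quench limit acyl migration from O6 to O7.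

**Compound list**

1 | methyl isobutyrate | COC(=O)C(C)C | starting material
2 | 5-iodopent-1-yne | C#CCCCI | starting material
3 | lithium enolate of methyl isobutyrate | [Li]OC(OC)=C(C)C | intermediate (not isolated)
4 | methyl 2,2-dimethylhept-6-ynoate | COC(=O)C(C)(C)CCCC#C | intermediate
5 | trimethylaluminium, Me3Al | C[Al](C)C | starting material
6 | acetyl chloride | CC(Cl)=O | starting material
7 | methyl (6E)-7-(dimethylalumanyl)-2,2,6-trimethylhept-6-enoate | COC(=O)C(C)(C)CCC/C(C)=C/[Al](C)C | intermediate (not isolated)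
8 | methyl (6E)-2,2,6-trimethyl-8-oxonon-6-enoate | COC(=O)C(C)(C)CCC/C(C)=C/C(C)=O | intermediate
9 | methyl (6E)-2,2,6-trimethyl-8-[(triisopropylsilyl)oxy]nona-6,8-dienoate | COC(=O)C(C)(C)CCC/C(C)=C/C(=C)O[Si](C(C)C)(C(C)C)C(C)C | intermediate
10 | (6E)-2,2,6-trimethyl-8-[(triisopropylsilyl)oxy]nona-6,8-dienal | O=CC(C)(C)CCC/C(C)=C/C(=C)O[Si](C(C)C)(C(C)C)C(C)C | intermediate
11 | diethyl {2-[methoxy(methyl)amino]-2-oxoethyl}phosphonate | CCOP(=O)(CC(=O)N(C)OC)OCC | starting material
12 | (2E,8E)-N-methoxy-N,4,4,8-tetramethyl-10-[(triisopropylsilyl)oxy]undeca-2,8,10-trienamide | CON(C)C(=O)/C=C/C(C)(C)CCC/C(C)=C/C(=C)O[Si](C(C)C)(C(C)C)C(C)C | intermediate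
13 | (2E,8E)-4,4,8-trimethyl-10-[(triisopropylsilyl)oxy]undeca-2,8,10-trienal | O=C/C=C/C(C)(C)CCC/C(C)=C/C(=C)O[Si](C(C)C)(C(C)C)C(C)C | intermediate
14 | (1S,4aS,8aS)-4a,8,8-trimethyl-3-[(triisopropylsilyl)oxy]-1,2,4a,5,6,7,8,8a-octahydronaphthalene-1-carbaldehyde (trans-decalin; 6α-CHO, 5α-H, 10β-CH3, Δ8(9) silyl enol ether) | O=C[C@H]1CC(O[Si](C(C)C)(C(C)C)C(C)C)=C[C@@]2(C)CCCC(C)(C)[C@H]12 | intermediate
15 | triisopropyl{[(4aS,8aS)-5,5,8a-trimethyl-3,4,4a,5,6,7,8,8a-octahydronaphthalen-2-yl]oxy}silane | C1CC(O[Si](C(C)C)(C(C)C)C(C)C)=C[C@@]2(C)CCCC(C)(C)[C@H]12 | intermediate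
16 | 1-bromobut-2-yne | CC#CCBr | starting material
17 | tris(dimethylamino)sulfonium (4aS,8aS)-5,5,8a-trimethyl-3,4,4a,5,6,7,8,8a-octahydronaphthalen-2-olate | C1CC([O-])=C[C@@]2(C)CCCC(C)(C)[C@H]12.CN(C)[S+](N(C)C)N(C)C | intermediate (not isolated)
18 | 9-epi-14,15,17-trinorlabd-12-yn-8-one [(1S,4aS,8aS)-1-(but-2-yn-1-yl)-5,5,8a-trimethyloctahydronaphthalen-2(1H)-one; 9α side chain] | CC#CC[C@@H]1C(=O)CC[C@H]2C(C)(C)CCC[C@@]21C | intermediate (not isolated)
19 | 14,15,17-trinorlabd-12-yn-8-one [(1R,4aS,8aS)-1-(but-2-yn-1-yl)-5,5,8a-trimethyloctahydronaphthalen-2(1H)-one; 9β side chain] | CC#CC[C@H]1C(=O)CC[C@H]2C(C)(C)CCC[C@@]21C | intermediate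
20 | potassium Δ7-enolate of 19 | CC#CC[C@H]1C([O-])=CC[C@H]2C(C)(C)CCC[C@@]21C.[K+] | intermediate (not isolated)
21 | 14,15,17-trinorlabd-7-en-12-yn-8-yl trifluoromethanesulfonate | CC#CC[C@H]1C(OS(=O)(=O)C(F)(F)F)=CC[C@H]2C(C)(C)CCC[C@@]21C | intermediate
22 | methylzinc chloride, MeZnCl | C[Zn]Cl | starting material
23 | 14,15-dinorlabd-7-en-12-yne [(4aS,5S,8aS)-5-(but-2-yn-1-yl)-1,1,4a,6-tetramethyl-1,2,3,4,4a,5,8,8a-octahydronaphthalene] | CC#CC[C@H]1C(C)=CC[C@H]2C(C)(C)CCC[C@@]21C | intermediate
24 | 14,15-dinorlabd-12-yne-7α,8α-diol | CC#CC[C@H]1[C@](C)(O)[C@H](O)C[C@H]2C(C)(C)CCC[C@@]21C | intermediate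
25 | vinyl bromide | C=CBr | starting material
26 | (12E)-13-[chloridobis(cyclopentadienyl)zirconio]-14,15-dinorlabd-12-ene-7α,8α-diol (cyclopentadienyl drawn σ-bonded; hydroxyl groups drawn free, zirconium alkoxides in the flask) | C/C(=C\C[C@H]1[C@](C)(O)[C@H](O)C[C@H]2C(C)(C)CCC[C@@]21C)[Zr](Cl)(C1C=CC=C1)C1C=CC=C1 | intermediate (not isolated)
27 | labda-12E,14-diene-7α,8α-diol | C=C/C(C)=C/C[C@H]1[C@](C)(O)[C@H](O)C[C@H]2C(C)(C)CCC[C@@]21C | intermediate
28 | 8α-hydroxylabda-12E,14-dien-7-one | C=C/C(C)=C/C[C@H]1[C@](C)(O)C(=O)C[C@H]2C(C)(C)CCC[C@@]21C | intermediate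
29 | dipotassium 8-alkoxide Δ6-enolate of 28 | C=C/C(C)=C/C[C@H]1[C@](C)([O-])C([O-])=C[C@H]2C(C)(C)CCC[C@@]21C.[K+].[K+] | intermediate (not isolated)
30 | 6α,8α-dihydroxylabda-12E,14-dien-7-one | C=C/C(C)=C/C[C@H]1[C@](C)(O)C(=O)[C@H](O)[C@H]2C(C)(C)CCC[C@@]21C | intermediate
31 | angelic acid, (Z)-2-methylbut-2-enoic acid | C/C=C(/C)C(=O)O | starting material
32 | (Z)-2-methylbut-2-enoic 2,4,6-trichlorobenzoic anhydride | C/C=C(/C)C(=O)OC(=O)c1c(Cl)cc(Cl)cc1Cl | intermediate (not isolated)
33 | 8α-hydroxy-7-oxolabda-12E,14-dien-6α-yl (Z)-2-methylbut-2-enoate | C=C/C(C)=C/C[C@H]1[C@](C)(O)C(=O)[C@H](OC(=O)/C(C)=C\C)[C@H]2C(C)(C)CCC[C@@]21C | intermediate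
34 | 7β,8α-dihydroxylabda-12E,14-dien-6α-yl (Z)-2-methylbut-2-enoate, (5S,6R,7S,8S,9R,10S), CNP0189082.1 | C=C/C(C)=C/C[C@H]1[C@](C)(O)[C@@H](O)[C@H](OC(=O)/C(C)=C\C)[C@H]2C(C)(C)CCC[C@@]21C | target

**Total step count:** 17. **Longest linear sequence:** 17 steps (from methyl isobutyrate).

**Steps most likely to fail**

Step 7. The cycloaddition may be too slow at temperatures where the catalyst still controls the outcome, because the C5–C10 bond joins a neopentyl carbon to a fully substituted diene terminus and the tether imposes the electronically less favoured orientation. On warming, protodesilylation of the dienol ether and erosion of endo/exo and facial selectivity can follow. The fallback replaces catalyst control by a covalently bound auxiliary and sets out from aldehyde 10. Horner–Wadsworth–Emmons olefination with diethyl {2-[(4S)-4-benzyl-2-oxo-1,3-oxazolidin-3-yl]-2-oxoethyl}phosphonate (LiCl, iPr2NEt, MeCN) should give (4S)-4-benzyl-3-[(2E,8E)-4,4,8-trimethyl-10-(triisopropylsilyloxy)undeca-2,8,10-trienoyl]-1,3-oxazolidin-2-one F1. Its Me2AlCl-promoted intramolecular Diels–Alder reaction (CH2Cl2, −30 °C) is expected to give the endo, trans-fused imide adduct F2. In the chelated s-cis model the benzyl group covers the Re face at C6, so the same Si-face addition results. Reductive removal of the auxiliary with LiBH4/MeOH in THF at 0 °C should give the primary alcohol [(1S,4aS,8aS)-4a,8,8-trimethyl-3-(triisopropylsilyloxy)-1,2,4a,5,6,7,8,8a-octahydronaphthalen-1-yl]methanol F3. Parikh–Doering oxidation of F3 returns to the route at aldehyde 14.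

Step 9. O-alkylation, proton transfer between enolate and product (leading to C7 alkylation or dialkylation) and an incomplete equilibration at C9 may lower the yield of the 9β ketone. The fallback builds the C9–C11 bond by aminomethylation and conjugate addition and sets out from silyl enol ether 15. Mannich reaction with dimethylmethyleneammonium iodide in CH2Cl2 should give the 9α-(dimethylaminomethyl) ketone F4. Quaternisation with MeI and elimination with NaHCO3 then give the 9-methylene ketone 14,15,16,17-tetranor-12,13-seco-type enone (1-methylidene decalone) F5. 1,4-Addition of Et2AlC≡CCH3 (from prop-1-ynyllithium and Et2AlCl, Et2O/toluene, −15 °C) to this s-cis enone, followed by protonation of the aluminium enolate from the α face and brief NaOMe/MeOH treatment, returns to the route at ketone 19.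

Step 15. Deprotonation of the hindered axial C6–H may be slow, and the dianion may undergo base-induced α-ketol rearrangement before it is oxidised. The fallback avoids the strong base and sets out from hydroxy ketone 28. Soft enolisation with Me3SiOTf/Et3N in CH2Cl2 at 0 °C should give the 7,8-bis(trimethylsilyloxy) Δ6-enol ether F6. Rubottom oxidation with dimethyldioxirane in acetone at −78 °C is expected to occur on the α face of the electron-rich enol ether in preference to the side-chain diene. Desilylation with citric acid in MeOH returns to the route at diol ketone 30.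

**Further compounds**

F1 | step 7 | (4S)-4-benzyl-3-[(2E,8E)-4,4,8-trimethyl-10-(triisopropylsilyloxy)undeca-2,8,10-trienoyl]-1,3-oxazolidin-2-one | C=C(O[Si](C(C)C)(C(C)C)C(C)C)/C=C(\C)CCCC(C)(C)/C=C/C(=O)N1[C@@H](Cc2ccccc2)COC1=O
F2 | step 7 | (4S)-4-benzyl-3-{[(1S,4aS,8aS)-4a,8,8-trimethyl-3-(triisopropylsilyloxy)-1,2,4a,5,6,7,8,8a-octahydronaphthalen-1-yl]carbonyl}-1,3-oxazolidin-2-one | O=C([C@H]1CC(O[Si](C(C)C)(C(C)C)C(C)C)=C[C@@]2(C)CCCC(C)(C)[C@H]12)N1[C@@H](Cc2ccccc2)COC1=O
F3 | step 7 | [(1S,4aS,8aS)-4a,8,8-trimethyl-3-(triisopropylsilyloxy)-1,2,4a,5,6,7,8,8a-octahydronaphthalen-1-yl]methanol | OC[C@H]1CC(O[Si](C(C)C)(C(C)C)C(C)C)=C[C@@]2(C)CCCC(C)(C)[C@H]12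
F4 | step 9 | (1R,4aS,8aS)-1-[(dimethylamino)methyl]-5,5,8a-trimethyloctahydronaphthalen-2(1H)-one | CN(C)C[C@@H]1C(=O)CC[C@H]2C(C)(C)CCC[C@@]21C
F5 | step 9 | (4aS,8aS)-5,5,8a-trimethyl-1-methylideneoctahydronaphthalen-2(1H)-one | C=C1C(=O)CC[C@H]2C(C)(C)CCC[C@@]21C
F6 | step 15 | 7,8α-bis(trimethylsilyloxy)labda-6,12E,14-triene | C=C/C(C)=C/C[C@H]1[C@](C)(O[Si](C)(C)C)C(O[Si](C)(C)C)=C[C@H]2C(C)(C)CCC[C@@]21C
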